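**Retrosynthetic overview**
- Feature used: in ring B the ether carbon C1' and the hydroxyl carbon C6' are neighbours, and C6' is flanked on its other side by the C5' bromine. Ring A (2,3,4-tribromo-6-methoxyphenyl) hangs on the ether oxygen.
- The C6'–OH bond is traced back to C6'–I (iodine–magnesium exchange, borylation, oxidation); iodine is the one halogen that can be addressed beside five bromines.
- Key disconnection: O–C1' and C6'–I are cut together across a C1'≡C6' aryne (3,5-dibromobenzyne), which takes up cesium 2,3,4-tribromo-6-methoxyphenolate and iodine from C4F9I in one three-component coupling.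
- The aryne precursor, 2,4-dibromo-6-(trimethylsilyl)phenyl triflate, comes from 2,4,6-tribromophenol (O-silylation, Br–Li exchange with O→C silyl shift, triflation). The ring A phenol comes from 5-bromo-2-methoxyphenol by dibromination, which fixes all three bromine positions without ambiguity.
- No ring is formed at any stage; both benzene rings are bought and only joined.

Key step: step 5

Remark: ring B is numbered C1' (ether oxygen), C2' (H), C3' (Br), C4' (H), C5' (Br), C6' (OH); the target has no stereocentre, and 5-bromo-2-methoxyphenol, 2,4,6-tribromophenol and nonafluoro-1-iodobutane are taken as purchasable.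

**Step 1**
Reactants: 1 5-bromo-2-methoxyphenol
Product: 2 2,3,4-tribromo-6-methoxyphenol
Conditions: Br2 (2.05 equiv), AcOH, 15 °C → rt; aq. NaHSO3 work-up
Reagents that add atoms: bromine, BrBr
Why: Electrophilic aromatic bromination in which the free hydroxyl sends the two new bromines to its open ortho and para carbons, while the remaining C–H (only ortho to OMe, meta to OH) should stay untouched at this stoichiometry.

**Step 2**
Reactants: 2 2,3,4-tribromo-6-methoxyphenol
Product: 3 cesium 2,3,4-tribromo-6-methoxyphenolate
Conditions: CsOH·H2O (1.0 equiv), MeOH, rt; evaporate; toluene azeotrope; 60 °C, vacuum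
Reagents that add atoms: cesium hydroxide monohydrate, [Cs+].[OH-].O
Why: Acid–base salt formation of an acidic polybromophenol, after which drying removes every proton source that could later quench the aryl anion of the key step.

**Step 3**
Reactants: 4 2,4,6-tribromophenol
Product: 5 trimethyl(2,4,6-tribromophenoxy)silane
Conditions: (Me3Si)2NH (0.7 equiv), THF, reflux; evaporate, use crude
Reagents that add atoms: hexamethyldisilazane, C[Si](C)(C)N[Si](C)(C)C
Why: O-Silylation of a phenol with hexamethyldisilazane, driven by loss of ammonia and leaving no salt behind.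

**Step 4**
Reactants: 5 trimethyl(2,4,6-tribromophenoxy)silane
Product: 8 2,4-dibromo-6-(trimethylsilyl)phenyl trifluoromethanesulfonate, via aryllithium 6 (not isolated), via lithium phenolate 7 (not isolated)
Conditions: n-BuLi (1.05 equiv), THF, −100 → −80 °C; then Tf2O (1.2 equiv), −100 → −78 °C; cold aq. NaHCO3
Reagents that add atoms: trifluoromethanesulfonic anhydride, O=S(=O)(OS(=O)(=O)C(F)(F)F)C(F)(F)F; n-butyllithium, [Li]CCCC (lithium stays only in 6 and 7)
Why: Bromine–lithium exchange at one of the two equivalent ortho bromines (favoured by the neighbouring silyloxy oxygen) is followed by an anionic 1,3 O→C silyl shift (retro-Brook rearrangement) and O-triflation of the phenolate, the usual way from ortho-bromophenols to ortho-silylaryl triflates.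

**Step 5**
Reactants: 3 cesium 2,3,4-tribromo-6-methoxyphenolate (2.0 equiv); 8 2,4-dibromo-6-(trimethylsilyl)phenyl trifluoromethanesulfonate (1.0 equiv); 9 nonafluoro-1-iodobutane (5 equiv)
Product: 12 1,5-dibromo-2-iodo-3-(2,3,4-tribromo-6-methoxyphenoxy)benzene, via 3,5-dibromobenzyne 10 (not isolated), via aryl cesium adduct 11 (not isolated)
Conditions: CsF (2.5 equiv), 4 Å MS, DME, 0 °C → rt, dark
Reagents that add atoms: nonafluoro-1-iodobutane (9), FC(F)(F)C(F)(F)C(F)(F)C(F)(F)I
Why: Proposed new method: fluoride attacks the silicon of 8 and triflate leaves to give aryne 10, the phenoxide oxygen of 3 adds to the aryne carbon C1', and the aryl cesium 11 formed at C6' takes iodine from 9 by attack at iodine, so the O–C1' and C6'–I bonds are made in one flask. The closest known reaction type is the fluoride-triggered three-component coupling of ortho-silylaryl triflates in which a heteroatom nucleophile adds to the aryne and the aryl anion is caught by a halogen donor such as a perfluoroalkyl iodide; a crowded phenoxide as the nucleophile on a brominated aryne is the untested part. No ring closes and no stereocentre is formed. The selectivity needed is regiochemical: the inductive pull of the C5' bromine distorts the triple bond so that the remote carbon C1' is the more electrophilic one and the negative charge builds up next to bromine at C6', while the C3' bromine, para to C6', should exert only a small opposing effect. The second requirement is that iodine transfer outruns loss of bromide from 11 and protonation, which the excess of 9, the aprotic ether solvent and the dry preformed salt 3 are meant to secure; the spent donor should collapse to octafluorobut-1-ene and CsF. Phenoxide 3 has no free ortho or para carbon, so it should not be halogenated itself, and it is used in excess because part of it may be lost to the perfluoroalkene.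

**Step 6**
Reactants: 12 1,5-dibromo-2-iodo-3-(2,3,4-tribromo-6-methoxyphenoxy)benzene
Product: 15 2,4-dibromo-6-(2,3,4-tribromo-6-methoxyphenoxy)phenol, via arylmagnesium chloride 13 (not isolated), via dimethyl arylboronate 14 (not isolated)
Conditions: iPrMgCl·LiCl (1.05 equiv), THF, −78 °C; B(OMe)3 (2 equiv), −78 → 0 °C; then AcOH, 30% aq. H2O2, 0 °C → rt; aq. Na2S2O3
Reagents that add atoms: hydrogen peroxide, OO; isopropylmagnesium chloride–lithium chloride, CC(C)[Mg]Cl.[Li+].[Cl-] (magnesium and chlorine stay only in 13); trimethyl borate, COB(OC)OC (boron stays only in 14)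
Why: Iodine–magnesium exchange is far faster at the activated C6'–I bond than at any C–Br bond at −78 °C, where the ortho-bromoaryl Grignard reagent should also be stable, and borylation followed by peroxide oxidation (1,2-shift of aryl from boron to oxygen) under acidic rather than alkaline conditions should give the phenol with little protodeboronation.

**Compound list**
1 | 5-bromo-2-methoxyphenol | COc1ccc(Br)cc1O | starting material
2 | 2,3,4-tribromo-6-methoxyphenol | COc1cc(Br)c(Br)c(Br)c1O | intermediate
3 | cesium 2,3,4-tribromo-6-methoxyphenolate | COc1cc(Br)c(Br)c(Br)c1[O-].[Cs+] | intermediate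
4 | 2,4,6-tribromophenol | Oc1c(Br)cc(Br)cc1Br | starting material
5 | trimethyl(2,4,6-tribromophenoxy)silane | C[Si](C)(C)Oc1c(Br)cc(Br)cc1Br | intermediate
6 | [3,5-dibromo-2-(trimethylsilyloxy)phenyl]lithium | C[Si](C)(C)Oc1c(Br)cc(Br)cc1[Li] | intermediate
7 | lithium 2,4-dibromo-6-(trimethylsilyl)phenolate | C[Si](C)(C)c1cc(Br)cc(Br)c1[O-].[Li+] | intermediate
8 | 2,4-dibromo-6-(trimethylsilyl)phenyl trifluoromethanesulfonate | C[Si](C)(C)c1cc(Br)cc(Br)c1OS(=O)(=O)C(F)(F)F | intermediate
9 | nonafluoro-1-iodobutane | FC(F)(F)C(F)(F)C(F)(F)C(F)(F)I | starting material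
10 | 3,5-dibromobenzyne (3,5-dibromo-1,2-didehydrobenzene) | BrC1=CC(Br)=CC#C1 | intermediate
11 | [2,4-dibromo-6-(2,3,4-tribromo-6-methoxyphenoxy)phenyl]cesium | COc1cc(Br)c(Br)c(Br)c1Oc1cc(Br)cc(Br)c1[Cs] | intermediate
12 | 1,5-dibromo-2-iodo-3-(2,3,4-tribromo-6-methoxyphenoxy)benzene | COc1cc(Br)c(Br)c(Br)c1Oc1cc(Br)cc(Br)c1I | intermediate
13 | [2,4-dibromo-6-(2,3,4-tribromo-6-methoxyphenoxy)phenyl]magnesium chloride | COc1cc(Br)c(Br)c(Br)c1Oc1cc(Br)cc(Br)c1[Mg]Cl | intermediate
14 | dimethyl [2,4-dibromo-6-(2,3,4-tribromo-6-methoxyphenoxy)phenyl]boronate | COc1cc(Br)c(Br)c(Br)c1Oc1cc(Br)cc(Br)c1B(OC)OC | intermediate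
15 | 2,4-dibromo-6-(2,3,4-tribromo-6-methoxyphenoxy)phenol | COc1cc(Br)c(Br)c(Br)c1Oc1cc(Br)cc(Br)c1O | target

Total step count: 6
Longest linear sequence: 4 steps (steps 1, 2, 5, 6, or steps 3, 4, 5, 6)

**Steps most likely to fail**

Step 5 (bears the label "Proposed new method:"). After the phenoxide has added, the aryl cesium at C6' may expel the neighbouring C5' bromide or pick up a proton before it reaches the iodine of 9. The crowded, weakly basic phenoxide may also lose the race for the aryne to fluoride, add the other way round, or be drained by the perfluoroalkene released from the spent iodine donor. The fallback uses known chemistry, sets out from phenol 2 and returns at iodide 12. Commercial 2,4-dibromo-6-fluoroaniline (Nc1c(F)cc(Br)cc1Br) is oxidised with NaBO3·4H2O in AcOH at 55 °C to 1,5-dibromo-3-fluoro-2-nitrobenzene F1. Nucleophilic aromatic substitution of its fluoride by 2 (K2CO3, DMF, 60 °C) should give 1,5-dibromo-2-nitro-3-(2,3,4-tribromo-6-methoxyphenoxy)benzene F2. Reduction with Fe powder and NH4Cl in EtOH/H2O at 70 °C, which leaves C–Br bonds alone, should give 2,4-dibromo-6-(2,3,4-tribromo-6-methoxyphenoxy)aniline F3. Diazotisation with NaNO2 in H2SO4/AcOH at 0–10 °C gives 2,4-dibromo-6-(2,3,4-tribromo-6-methoxyphenoxy)benzenediazonium hydrogensulfate F4, which aqueous KI converts into 12 (Sandmeyer-type iodination). In this fallback the ether bond is made by addition–elimination at a nitro-activated carbon and the C6' heteroatom is fixed by the nitro group from the start, so no aryl anion next to bromine and no regiochemical choice arises.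

Step 6. Boron may be lost from the crowded, electron-poor C6' boronate by protonolysis before the aryl group shifts to oxygen, or borylation of the doubly ortho-substituted Grignard reagent may stay incomplete; either way the hydrodeiodinated ether would result. The fallback sets out from iodide 12 and returns at target 15. The Grignard reagent 13, made as before, is treated at −78 → 0 °C with tert-butyl peroxybenzoate, so that the carbanion attacks peroxide oxygen directly and gives 1,5-dibromo-2-tert-butoxy-3-(2,3,4-tribromo-6-methoxyphenoxy)benzene F5. Cleavage of the tert-butyl ether with CF3CO2H in CH2Cl2 at 0 °C then gives 15. No boron intermediate is involved, and the methyl ether of ring A should survive the acid.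

Step 4. Bromine–lithium exchange may not stay confined to an ortho bromine, the O→C silyl shift may be incomplete or go between molecules, and the crowded phenolate 7 may be triflated only in part, giving mixtures of silylated and desilylated phenols. The fallback sets out from 2,4,6-tribromophenol 4 and returns at triflate 8. Protection with MOMCl and iPr2NEt in CH2Cl2 gives 1,3,5-tribromo-2-(methoxymethoxy)benzene F6. Chelation-assisted ortho bromine–lithium exchange (n-BuLi, THF, −100 °C) and quenching with Me3SiCl put silicon on carbon intermolecularly, giving [3,5-dibromo-2-(methoxymethoxy)phenyl]trimethylsilane F7. Mild acetal cleavage with ZnBr2 and n-PrSH in CH2Cl2 at 0 °C, chosen to spare the aryl–silicon bond, gives 2,4-dibromo-6-(trimethylsilyl)phenol F8. Triflation with Tf2O and pyridine in CH2Cl2 at 0 °C gives 8.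

**Further compounds**
F1 | step 5 | 1,5-dibromo-3-fluoro-2-nitrobenzene | O=[N+]([O-])c1c(F)cc(Br)cc1Br
F2 | step 5 | 1,5-dibromo-2-nitro-3-(2,3,4-tribromo-6-methoxyphenoxy)benzene | COc1cc(Br)c(Br)c(Br)c1Oc1cc(Br)cc(Br)c1[N+](=O)[O-]
F3 | step 5 | 2,4-dibromo-6-(2,3,4-tribromo-6-methoxyphenoxy)aniline | COc1cc(Br)c(Br)c(Br)c1Oc1cc(Br)cc(Br)c1N
F4 | step 5 | 2,4-dibromo-6-(2,3,4-tribromo-6-methoxyphenoxy)benzenediazonium hydrogensulfate | COc1cc(Br)c(Br)c(Br)c1Oc1cc(Br)cc(Br)c1[N+]#N.OS(=O)(=O)[O-]
F5 | step 6 | 1,5-dibromo-2-tert-butoxy-3-(2,3,4-tribromo-6-methoxyphenoxy)benzene | COc1cc(Br)c(Br)c(Br)c1Oc1cc(Br)cc(Br)c1OC(C)(C)C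
F6 | step 4 | 1,3,5-tribromo-2-(methoxymethoxy)benzene | COCOc1c(Br)cc(Br)cc1Br
F7 | step 4 | [3,5-dibromo-2-(methoxymethoxy)phenyl]trimethylsilane | COCOc1c(Br)cc(Br)cc1[Si](C)(C)C
F8 | step 4 | 2,4-dibromo-6-(trimethylsilyl)phenol | C[Si](C)(C)c1cc(Br)cc(Br)c1O
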